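**Retrosynthetic overview**

1. The target is a butenolide (ring atoms O1, C2 carbonyl, C3, C4, C5) with exocyclic C6 and the carbinol carbon C1' on C3. The route rests on the ring alkene C3=C4, where the C1' carbinol (on C3) and bromine (on C4) sit side by side: this is the pattern bromide and butanal leave on the β- and α-carbons of a 2-ynoate.
2. C6–I is made last: ICl addition to the C5=C6 methylene lactone and loss of HCl give the (Z)-iodomethylene; C5=C6 itself comes from loss of HCl out of a 5-chloromethyl lactone.
3. The butenolide is the only ring. It closes by O1–C2 lactonisation once the C5 oxygen is unmasked, after the key step.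
4. Key disconnection: C4–Br and C3–C1' together, by coupling Me3SiBr, a γ-silyloxy ynoate (C2 to C6 in place, C6 as CH2Cl) and butanal under a chiral oxazaborolidinium cation, which also sets (R)-C1'.
5. The ynoate is cut at C4–C5 into lithiated methyl propiolate and chloroacetaldehyde, followed by O-silylation.

Key step: step 3

Remark: chloroacetaldehyde is used as the anhydrous monomer, dried azeotropically and distilled from the commercial aqueous solution just before use, because the hydrate would quench the lithium acetylide.

**Route**

Step 1
Reactants: 1 methyl propiolate; 2 chloroacetaldehyde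
Product: 4 methyl 5-chloro-4-hydroxypent-2-ynoate (racemic), via methyl 3-lithiopropiolate 3 (not isolated)
Conditions: LiN(SiMe3)2, THF, −78 °C; then 2 (anhydrous, in THF), −78 °C; AcOH quench at −78 °C
Reagents that add atoms: none
Why: Acetylide 1,2-addition to an aldehyde: the lithiated propiolate is stable at −78 °C and adds to the unhindered aldehyde, the cold acidic quench keeps the chlorohydrin alkoxide from closing to an epoxide, and the new carbinol centre may be racemic because it becomes sp2 in step 5.

Step 2
Reactants: 4 methyl 5-chloro-4-hydroxypent-2-ynoate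
Product: 5 methyl 4-[(tert-butyldimethylsilyl)oxy]-5-chloropent-2-ynoate (racemic)
Conditions: TBSOTf, 2,6-lutidine, CH2Cl2, −78 → 0 °C
Reagents that add atoms: tert-butyldimethylsilyl trifluoromethanesulfonate, CC(C)(C)[Si](C)(C)OS(=O)(=O)C(F)(F)F
Why: Silyl ether formation with a silyl triflate and a hindered pyridine base is fast at low temperature and avoids the amine-promoted isomerisation of γ-hydroxy ynoates to γ-oxo enoates.

Step 3
Reactants: 5 methyl 4-[(tert-butyldimethylsilyl)oxy]-5-chloropent-2-ynoate; 6 butanal
Product: 9 methyl (2E)-3-bromo-4-[(tert-butyldimethylsilyl)oxy]-5-chloro-2-[(1R)-1-hydroxybutyl]pent-2-enoate (two epimers at the silyloxy carbon), via silyl bromoallenolate 7 (not isolated), via O-trimethylsilyl aldol adduct 8 (not isolated)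
Conditions: Me3SiBr (1.3 equiv), (S)-3,3-diphenyl-1-(2-methylphenyl)tetrahydro-1H,3H-pyrrolo[1,2-c][1,3,2]oxazaborole (20 mol %), (CF3SO2)2NH (20 mol %), EtCN, −78 → −40 °C; then 1 M HCl, THF, 0 °C
Reagents that add atoms: bromotrimethylsilane, C[Si](C)(C)Br
Why: Proposed new method: bromide from Me3SiBr should add 1,4 to ynoate 5 at C4 and leave silyl bromoallenolate 7, whose enolate carbon C3 then adds to butanal bound to the boron cation in a Mukaiyama-type aldol, so that C4–Br, C3–C1' and the carbinol arise in one flask (silyl transfer gives 8, hydrolysed to 9 on work-up) and no ring is closed. The closest known reaction type is the oxazaborolidinium-catalysed three-component halo-aldol (β-halo Morita–Baylis–Hillman) coupling of Me3SiI or Me3SiBr with propiolate esters and aldehydes; the extension is to an internal ynoate with a γ-silyloxy group, which has to give a tetrasubstituted bromoalkene. The C1' stereocentre is under catalyst control: with the aldehyde held by B–O coordination and a formyl C–H···O contact, an aryl group of the (S)-catalyst is expected to screen the re face, and si-face attack gives the (R)-carbinol (priorities O > alkenyl > propyl); the sense is to be confirmed by Mosher ester analysis on the first batch, the enantiomeric catalyst being used if it proves reversed. The step needs β-selective bromide addition, secured by the ester polarisation of the alkyne and helped by the inductive pull of the γ-oxygen, and it needs the (2E) geometry with ester and C5 cis, expected because the reacting lobe at C3 lies in the plane of the two C4 substituents and the aldehyde should pass the bromine rather than the branched CH(OTBS)CH2Cl group. Loss of silyloxide from 7 is not expected, since the enolate π system is orthogonal to the C3=C4 π bond through which such an elimination would have to run. The racemic C5 centre makes 9 a pair of epimers that converge in step 5, and any (2Z) isomer cannot lactonise in step 4 and is separated there.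

Step 4
Reactants: 9 methyl (2E)-3-bromo-4-[(tert-butyldimethylsilyl)oxy]-5-chloro-2-[(1R)-1-hydroxybutyl]pent-2-enoate
Product: 11 4-bromo-5-(chloromethyl)-3-[(1R)-1-hydroxybutyl]furan-2(5H)-one (two C5 epimers), via dihydroxy ester 10 (not isolated)
Conditions: HF (48% aq), MeCN, 0 °C → rt; then cat. p-toluenesulfonic acid monohydrate (p-TsOH·H2O), CH2Cl2, rt
Reagents that add atoms: none
Why: Acidic fluoride desilylation (no alkoxide, hence no epoxide from the chlorohydrin) frees the C5 hydroxyl, which sits cis to the ester on the tetrasubstituted alkene and closes the butenolide by acid-catalysed lactonisation (transesterification), while the (R)-carbinol on C1' is untouched and cannot lactonise itself because that would give a four-membered ring.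

Step 5
Reactants: 11 4-bromo-5-(chloromethyl)-3-[(1R)-1-hydroxybutyl]furan-2(5H)-one
Product: 12 4-bromo-3-[(1R)-1-hydroxybutyl]-5-methylidenefuran-2(5H)-one
Conditions: DBU (1.1 equiv), CH2Cl2, −20 → 0 °C
Reagents that add atoms: none
Why: E1cB dehydrochlorination: C5–H is γ to the lactone carbonyl, its removal gives a 2-furanolate that expels chloride from the adjacent CH2Cl, and the C5 centre disappears, so both epimers should give the same cross-conjugated methylene butenolide.

Step 6
Reactants: 12 4-bromo-3-[(1R)-1-hydroxybutyl]-5-methylidenefuran-2(5H)-one
Product: 14 (5Z)-4-bromo-3-[(1R)-1-hydroxybutyl]-5-(iodomethylidene)furan-2(5H)-one, via iodochloride adduct 13 (not isolated)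
Conditions: ICl (1.05 equiv), CH2Cl2, −78 → 0 °C, dark; then Et3N, 0 °C → rt; then cat. I2, visible light, rt
Reagents that add atoms: iodine monochloride, ClI
Why: Electrophilic halogen addition followed by dehydrohalogenation: the iodine of ICl should attack the terminal C6 of the enol-ester alkene, chloride caps the C5 oxocarbenium ion, Et3N removes HCl across C6–C5, and the Z isomer (iodine on the O1 side, away from the C4 bromine) is the thermodynamic one, to which iodine-atom catalysed equilibration should channel any E isomer without touching C1'.

**Compound list**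

1 | methyl propiolate | C#CC(=O)OC | starting material
2 | chloroacetaldehyde | ClCC=O | starting material
3 | methyl 3-lithiopropiolate | [Li]C#CC(=O)OC | intermediate
4 | methyl 5-chloro-4-hydroxypent-2-ynoate (racemic) | COC(=O)C#CC(O)CCl | intermediate
5 | methyl 4-[(tert-butyldimethylsilyl)oxy]-5-chloropent-2-ynoate (racemic) | COC(=O)C#CC(CCl)O[Si](C)(C)C(C)(C)C | intermediate
6 | butanal | CCCC=O | starting material
7 | 3-bromo-4-[(tert-butyldimethylsilyl)oxy]-5-chloro-1-methoxy-1-[(trimethylsilyl)oxy]penta-1,2-diene (silyl bromoallenolate) | COC(O[Si](C)(C)C)=C=C(Br)C(CCl)O[Si](C)(C)C(C)(C)C | intermediate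
8 | methyl (2E)-3-bromo-4-[(tert-butyldimethylsilyl)oxy]-5-chloro-2-[(1R)-1-[(trimethylsilyl)oxy]butyl]pent-2-enoate | CCC[C@@H](O[Si](C)(C)C)/C(=C(\Br)C(CCl)O[Si](C)(C)C(C)(C)C)C(=O)OC | intermediate
9 | methyl (2E)-3-bromo-4-[(tert-butyldimethylsilyl)oxy]-5-chloro-2-[(1R)-1-hydroxybutyl]pent-2-enoate | CCC[C@@H](O)/C(=C(\Br)C(CCl)O[Si](C)(C)C(C)(C)C)C(=O)OC | intermediate
10 | methyl (2E)-3-bromo-5-chloro-4-hydroxy-2-[(1R)-1-hydroxybutyl]pent-2-enoate | CCC[C@@H](O)/C(=C(\Br)C(O)CCl)C(=O)OC | intermediate
11 | 4-bromo-5-(chloromethyl)-3-[(1R)-1-hydroxybutyl]furan-2(5H)-one | CCC[C@@H](O)C1=C(Br)C(CCl)OC1=O | intermediate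
12 | 4-bromo-3-[(1R)-1-hydroxybutyl]-5-methylidenefuran-2(5H)-one | CCC[C@@H](O)C1=C(Br)C(=C)OC1=O | intermediate
13 | 4-bromo-5-chloro-3-[(1R)-1-hydroxybutyl]-5-(iodomethyl)furan-2(5H)-one | CCC[C@@H](O)C1=C(Br)C(Cl)(CI)OC1=O | intermediate
14 | (5Z)-4-bromo-3-[(1R)-1-hydroxybutyl]-5-(iodomethylidene)furan-2(5H)-one | CCC[C@@H](O)C1=C(Br)/C(=C/I)OC1=O | target

**Step count and risks**

Total step count: 6. Longest linear sequence: 6 steps.

Step 3 is the riskiest. The enantioface discrimination at butanal may be weak: the racemic silyloxy centre of 7 can oppose the catalyst in one epimer series, and a warmer reaction forced by slow bromide addition to the hindered internal ynoate would erode it further. The fallback resets the carbinol by known reagent control and sets out from 9 of low enantiomeric purity. Oxidation with Dess–Martin periodinane (NaHCO3, CH2Cl2, 0 °C) should give methyl (2E)-3-bromo-2-butanoyl-4-[(tert-butyldimethylsilyl)oxy]-5-chloropent-2-enoate F1. F1 is reduced at once by Corey–Bakshi–Shibata reduction [(S)-1-methyl-3,3-diphenyltetrahydro-1H,3H-pyrrolo[1,2-c][1,3,2]oxazaborole, catecholborane, toluene, −78 °C]. The tetrasubstituted alkenyl group acts as the large substituent there, so the (R)-alcohol is expected, and the fallback comes back to the route at 9.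

Step 6 is next. The halogen addition may not hold (ICl lost again from 13, or deiodination back to 12 when base is added), and E to Z control may be incomplete. The fallback sets out from 12. N-Iodosuccinimide in aqueous acetone at 0 °C should give, by iodohydroxylation, the lactol 4-bromo-5-hydroxy-3-[(1R)-1-hydroxybutyl]-5-(iodomethyl)furan-2(5H)-one F2. Acid-catalysed dehydration (p-toluenesulfonic acid monohydrate, toluene, molecular sieves, 60 °C) runs through the C5 oxocarbenium ion under thermodynamic control and should return to the route at 14.

Step 1 is third. The thermally labile lithiated propiolate 3 may decompose before capture if the aldehyde arrives partly hydrated or oligomeric, and the chlorohydrin alkoxide may close to an alkynyl epoxide. The fallback installs the ester last and sets out from 2. Excess HC≡CMgBr (THF, 0 °C), which tolerates an imperfect aldehyde, should give 1-chlorobut-3-yn-2-ol F3. Silylation (TBSOTf, 2,6-lutidine, CH2Cl2, −78 °C) gives tert-butyl[(1-chlorobut-3-yn-2-yl)oxy]dimethylsilane F4. Deprotonation with n-BuLi (THF, −78 °C) gives the lithium acetylide [3-[(tert-butyldimethylsilyl)oxy]-4-chlorobut-1-yn-1-yl]lithium F5, and methyl chloroformate then returns to the route at 5.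

**Further compounds**

F1 | step 3 | methyl (2E)-3-bromo-2-butanoyl-4-[(tert-butyldimethylsilyl)oxy]-5-chloropent-2-enoate | CCCC(=O)/C(=C(\Br)C(CCl)O[Si](C)(C)C(C)(C)C)C(=O)OC
F2 | step 6 | 4-bromo-5-hydroxy-3-[(1R)-1-hydroxybutyl]-5-(iodomethyl)furan-2(5H)-one | CCC[C@@H](O)C1=C(Br)C(O)(CI)OC1=O
F3 | step 1 | 1-chlorobut-3-yn-2-ol (racemic) | C#CC(O)CCl
F4 | step 1 | tert-butyl[(1-chlorobut-3-yn-2-yl)oxy]dimethylsilane (racemic) | C#CC(CCl)O[Si](C)(C)C(C)(C)C
F5 | step 1 | [3-[(tert-butyldimethylsilyl)oxy]-4-chlorobut-1-yn-1-yl]lithium | [Li]C#CC(CCl)O[Si](C)(C)C(C)(C)C
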